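A flat line of links looks like an equilibrium, yet it says nothing of how the material split on its way there.

| flask | solid first end groups | second end groups | remark | time |
|---|---|---|---|---|
| oak | 5 mM | 4.75 mM | the very flask that is asked about, followed so far |  |
| alder | 5 mM | 9.5 mM | run made earlier |  |
| flask | 5.0 mM | 4.75 mM |  | 2.5 h |

- oak (time / min: links / %, solid first end groups / %): 20.0: 25.4, 0.4; 50.0: 27.0, 0.3; 90.0: 26.4, 0; 150: 24.9, 0
- alder (time / min: links / %, solid first end groups / %): 1.33: 11.1, 80.7; 3.00: 23.2, 57.2; 6.00: 43.7, 16.2; 15.0: 54.7, 1.3

(each reading ± 1 percentage point)

1. links, in percent of the solid first end groups first charged, at 2.5 h
2. the remedy with the largest gain of links, or "none" below 2 percentage points (zeta / alpha / beta / none)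
3. links present, with what was taken out counted in, in percent of the solid first end groups first charged, after zeta
4. links present, with what was taken out counted in, in percent of the solid first end groups first charged, after alpha

- zeta: at 2.5 h take out 90% of the links then present, then wait 5.0 h
- alpha: at 2.5 h add second end groups, 50.0% of the amount charged, then wait 5.0 h
- beta: change nothing and wait 5.0 h more

- links taken out counts as made
- at the start none of the solid first end groups is in solution
- additions bring no volume worth counting

Take it that each first end group that reacts costs one second end group, whether or not it ends as a link, and that links take a share [second end groups]/([second end groups]+h) of what reacts. The alder run, at its last reading, holds links equal to 55.4% of the solid consumed, at a mean [second end groups] of 7.03 mM. So h = 5.66 mM, the even-split level: the [second end groups] at which links take half of what reacts.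

Summing the share as [second end groups] falls gives what does not become links: h·ln(([start]+h)/([end]+h)). In this flask, second end groups are the limiting reagent, since 4.75 mM stands below 5.0 mM, so [end] is zero and links come to 26.0%. The oak readings stay flat from 20.0 min to 150 min, so beta is reckoned to gain nothing. With [end] at zero, zeta is reckoned to gain nothing as well, on the further assumption, which flat readings cannot show, that links have no back step. Alpha meets the 5.00% left unreacted at a share of 28.5%, a gain of 1.4 percentage points, below the 2 points needed.

The forecast gives 26%, 26% after zeta, 26.5% after alpha and none as best, holding that “Removing links or adding second end groups should then achieve little”.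

The flask gives 25.6%, 25.6% after zeta and 27.0% after alpha, a gain of 1.4 points, so the best remedy is none.

    first end groups + second end groups → links (k = 5.70 M⁻¹ s⁻¹)
    first end groups + second end groups → rings, rate k2*[first end groups] as long as [second end groups] is above zero (k = 0.0330 s⁻¹)
    solid first end groups ⇌ first end groups, rate k3*(cs3 - [first end groups]) while solid is left; crystals form when [first end groups] > cs3 (solubility = 2.00 mM, k = 0.00630 s⁻¹)

At 3.66 min, the flask's rings use second end groups 2.3 times as fast as its links do. By 15.0 min, the flask holds links at 25.6% and rings at 69.4%.

A neighbour flask charged with 12 mM of second end groups stands above h and has the solid as its limiting reagent, since 5.0 mM is below that charge, so [end] is 7.00 mM and the rule gives 62.3%. The computed neighbour flask holds 61.8%.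

Readings and results are simulated from invented constants; scatter was added.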